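**Assumption:** The SMILES is read as the all-trans isomer, 5-[(1R,5S,6R)-6-(2,4-dihydroxybenzoyl)-5-(2,4-dihydroxyphenyl)-3-methylcyclohex-2-en-1-yl]-2,4-dihydroxybenzaldehyde. This is the exo (with respect to the aroyl group) Diels–Alder adduct of an (E)-chalcone and an (E)-1-aryl-3-methylbutadiene. The sense of induction of the new catalyst in step 6 cannot be predicted with certainty, so the antipode that gives this enantiomer is used (both are made from (R)- or (S)-BINOL).

## Retrosynthetic overview

1. Target ⇐ one-pot global deprotection of a protected cycloadduct (four aryl allyl ethers, two aryl acetates, aldehyde masked as its gem-diacetate).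
2. Cyclohexene (the only ring built) ⇐ exo- and enantioselective [4+2] cycloaddition of a tetra-O-allyl chalcone with an acetylated 1-aryl-3-methylbutadiene, catalysed by a chiral Brønsted acid; this sets all three stereocentres at once.
3. Chalcone ⇐ Claisen–Schmidt condensation of bis-allylated 2,4-dihydroxyacetophenone and 2,4-dihydroxybenzaldehyde.
4. Diene ⇐ Heck vinylation of isoprene with per-acetylated 5-bromo-2,4-dihydroxybenzaldehyde.
5. All three aromatic rings are purchased; no other ring is formed.

## Route

**Step 1**
Reactants: 1, 2,4-dihydroxyacetophenone; 2, allyl bromide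
Product: 3, 1-[2,4-bis(allyloxy)phenyl]ethan-1-one
Conditions: allyl bromide (3 equiv), K2CO3, cat. KI, DMF, 60 °C
Reagents that add atoms: allyl bromide, C=CCBr
Why: Williamson etherification; excess halide in warm DMF alkylates both the free 4-OH and the hydrogen-bonded 2-OH, and no stereocentre is involved.

**Step 2**
Reactants: 4, 2,4-dihydroxybenzaldehyde; 2, allyl bromide
Product: 5, 2,4-bis(allyloxy)benzaldehyde
Conditions: allyl bromide (2.5 equiv), K2CO3, DMF, 50 °C
Reagents that add atoms: allyl bromide, C=CCBr
Why: Williamson etherification of both phenols; the aldehyde is inert to carbonate and allyl bromide.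

**Step 3**
Reactants: 3, 1-[2,4-bis(allyloxy)phenyl]ethan-1-one; 5, 2,4-bis(allyloxy)benzaldehyde
Product: 6, (E)-1,3-bis[2,4-bis(allyloxy)phenyl]prop-2-en-1-one (tetra-O-allyl chalcone)
Conditions: KOH (aq.), EtOH, rt, 24–48 h
Reagents that add atoms: none
Why: Claisen–Schmidt crossed aldol condensation; only the ketone is enolisable, E1cB dehydration gives the (E)-enone, and aryl allyl ethers are stable to KOH/EtOH at rt.

**Step 4**
Reactants: 7, 5-bromo-2,4-dihydroxybenzaldehyde; 8, acetic anhydride
Product: 9, 4-bromo-6-(diacetoxymethyl)-1,3-phenylene diacetate (both phenols acetylated, CHO converted to CH(OAc)2)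
Conditions: Ac2O (neat), cat. H2SO4, 0 °C → rt; ice/NaHCO3 work-up
Reagents that add atoms: acetic anhydride, CC(=O)OC(C)=O
Why: Acid-catalysed O-acetylation with simultaneous acylal formation; this masks the aldehyde against the strong acid of step 6 and makes the aryl ring electron-poor, and every acetate is released later by one methanolysis.

**Step 5**
Reactants: 9, 4-bromo-6-(diacetoxymethyl)-1,3-phenylene diacetate; 10, isoprene
Product: 11, 4-(diacetoxymethyl)-6-[(1E)-3-methylbuta-1,3-dien-1-yl]-1,3-phenylene diacetate
Conditions: isoprene (5 equiv), Pd2(dba)3 (2.5 mol%), [HP(t-Bu)3]BF4 (10 mol%), Cy2NMe, dioxane, BHT, 70 °C, sealed tube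
Reagents that add atoms: isoprene, C=CC(C)=C
Why: Mizoroki–Heck vinylation of a 1,3-diene; aryl-Pd adds to the unsubstituted terminus of the monosubstituted vinyl group and β-H elimination from the π-allyl intermediate gives the conjugated (E)-1-aryl-3-methyl-1,3-diene, while the amine base leaves the acetates and acylal intact.

**Step 6**
Reactants: 6, tetra-O-allyl chalcone; 11, acetylated aryl diene
Product: 12, 4-{(1R,5S,6R)-6-[2,4-bis(allyloxy)benzoyl]-5-[2,4-bis(allyloxy)phenyl]-3-methylcyclohex-2-en-1-yl}-6-(diacetoxymethyl)-1,3-phenylene diacetate (aryl, aroyl and aryl groups all-trans)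
Conditions: 6 (1.0 equiv), 11 (1.5 equiv), chiral IDPi Brønsted acid (5 mol%), CH2Cl2, 5 Å MS, −20 °C, 48–72 h; Et3N quench. The catalyst is an imidodiphosphorimidate built from two 3,3'-bis[3,5-bis(trifluoromethyl)phenyl]-BINOL units with N-triflyl groups on both phosphorus atoms.
Reagents that add atoms: none
Why: Proposed new method: a confined chiral Brønsted acid catalyses the intermolecular Diels–Alder reaction of a non-chelating chalcone with an acyclic 1-aryl diene. The closest known reaction types are IDPi- and N-triflylphosphoramide-catalysed Diels–Alder reactions of enones, enals and acrylates with cyclopentadiene or siloxydienes, and the chelation-based chiral borate Diels–Alder reaction of 2'-hydroxychalcones. The reasoning is as follows: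
- **Chemoselective activation:** the ketone, made basic by four alkoxy donors, is the only site protonated; the aldehyde is masked as the acylal and the OAc-substituted diene is poorly basic, so hetero-Diels–Alder and cationic diene oligomerisation are suppressed.
- **Regiochemistry:** the O-protonated chalcone/IDPi ion pair is a LUMO-lowered dienophile that reacts in an asynchronous concerted [4+2], the diene CH2 terminus bonding to the β-carbon.
- **Exo selectivity (expected):** the anion-bound C=O–H+ end cannot sit beneath the diene inside the pocket, so the aroyl group points away; with the E-alkene and E-diene this gives the all-trans product.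
- **Enantioselectivity:** the pocket shields one enone face, setting the three stereocentres together.
- **Turnover:** the saturated product ketone is less basic than the chalcone and releases the catalyst.
- **Compatibility:** no free OH is present, so flavanone, flavylium or chromene formation is impossible, and allyl ethers, aryl acetates and the acylal tolerate catalytic anhydrous acid at −20 °C.

**Step 7**
Reactants: 12, protected cycloadduct
Product: 13, 5-[(1R,5S,6R)-6-(2,4-dihydroxybenzoyl)-5-(2,4-dihydroxyphenyl)-3-methylcyclohex-2-en-1-yl]-2,4-dihydroxybenzaldehyde (target)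
Conditions: Pd(PPh3)4 (10 mol%), K2CO3, degassed MeOH/THF, rt, under Ar; pH 5 buffer work-up
Reagents that add atoms: none
Why: Pd(0)-catalysed deallylation (π-allyl transfer to methoxide) and carbonate methanolysis of the two aryl acetates and the acylal (which returns the CHO) run in one pot under non-acidic conditions; this avoids acid-induced phenol–alkene cyclisation, and the only epimerisable centre (α to the ketone) already has the thermodynamic all-equatorial configuration.

## Compound list

1 | 2,4-dihydroxyacetophenone | CC(=O)c1ccc(O)cc1O | starting material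
2 | allyl bromide | C=CCBr | starting material
3 | 1-[2,4-bis(allyloxy)phenyl]ethan-1-one | CC(=O)c1ccc(OCC=C)cc1OCC=C | intermediate
4 | 2,4-dihydroxybenzaldehyde | O=Cc1ccc(O)cc1O | starting material
5 | 2,4-bis(allyloxy)benzaldehyde | O=Cc1ccc(OCC=C)cc1OCC=C | intermediate
6 | (E)-1,3-bis[2,4-bis(allyloxy)phenyl]prop-2-en-1-one | O=C(/C=C/c1ccc(OCC=C)cc1OCC=C)c1ccc(OCC=C)cc1OCC=C | intermediate
7 | 5-bromo-2,4-dihydroxybenzaldehyde | O=Cc1cc(Br)c(O)cc1O | starting material
8 | acetic anhydride | CC(=O)OC(C)=O | starting material
9 | 4-bromo-6-(diacetoxymethyl)-1,3-phenylene diacetate | CC(=O)OC(OC(C)=O)c1cc(Br)c(OC(C)=O)cc1OC(C)=O | intermediate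
10 | isoprene | C=CC(C)=C | starting material
11 | 4-(diacetoxymethyl)-6-[(1E)-3-methylbuta-1,3-dien-1-yl]-1,3-phenylene diacetate | CC(=O)OC(OC(C)=O)c1cc(/C=C/C(C)=C)c(OC(C)=O)cc1OC(C)=O | intermediate
12 | 4-{(1R,5S,6R)-6-[2,4-bis(allyloxy)benzoyl]-5-[2,4-bis(allyloxy)phenyl]-3-methylcyclohex-2-en-1-yl}-6-(diacetoxymethyl)-1,3-phenylene diacetate | CC1=C[C@@H](c2cc(C(OC(C)=O)OC(C)=O)c(OC(C)=O)cc2OC(C)=O)[C@H](C(=O)c2ccc(OCC=C)cc2OCC=C)[C@@H](c2ccc(OCC=C)cc2OCC=C)C1 | intermediate
13 | 5-[(1R,5S,6R)-6-(2,4-dihydroxybenzoyl)-5-(2,4-dihydroxyphenyl)-3-methylcyclohex-2-en-1-yl]-2,4-dihydroxybenzaldehyde | CC1=C[C@@H](c2cc(C=O)c(O)cc2O)[C@H](C(=O)c2ccc(O)cc2O)[C@@H](c2ccc(O)cc2O)C1 | target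

## Summary

**Total step count:** 7

**Longest linear sequence:** 4 steps (steps 1 → 3 → 6 → 7, or equally 4 → 5 → 6 → 7)

**Three steps most likely to fail**

1. **Step 6 (proposed new Brønsted-acid Diels–Alder).** Risks are low conversion, endo adduct instead of exo, acid-induced diene oligomerisation, or acylal ionisation. Fallback (known chemistry): switch from non-covalent acid catalysis to covalent chelation control. Mono-allylate only the 4-OH in step 1 to obtain the 2'-hydroxy chalcone, then run the established cycloaddition of 2'-hydroxychalcones with aryl dienes promoted by a chiral BINOL/VANOL-type borate (from B(OPh)3 or BH3·THF/AcOH). Separate the exo adduct by chromatography and continue with step 7 unchanged.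

2. **Step 5 (Heck with isoprene).** Risks are arylation at the wrong diene terminus, diene dimerisation or polymerisation, and partial ester loss. Fallback: use a preformed diene unit in a Suzuki–Miyaura coupling of 9 with (E)-(3-methylbuta-1,3-dien-1-yl)boronic acid pinacol ester (made by hydroboration of 2-methylbut-1-en-3-yne with pinacolborane) under anhydrous base. This fixes regiochemistry and E-geometry at the cost of one step.

3. **Step 7 (one-pot global deprotection).** Risks are C-allylation of the resorcinol phenoxides by π-allyl-Pd, incomplete deallylation, and air oxidation of the polyphenol. Fallback: change the protecting-group plan so that the chalcone also carries only acetates (Claisen–Schmidt with MOM ethers, MOM removal, then Ac2O, before the cycloaddition). The final step is then a plain K2CO3/MeOH methanolysis without palladium, at the cost of two extra steps.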